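The chroman is cut across the CH2–CH2 bridge of its dihydropyran ring: C4 is detached from aromatic C4a and C3 from the quaternary ether carbon C2, which leaves a vinyl group as a two-carbon linchpin. In one operation the C5 radical of a lactic acid-derived 2-tert-butyl-1,3-dioxolan-4-one adds to the vinyl terminus of an aryl(vinyl)boron ate complex (C2–C3, anti to tert-butyl, fixing C2) and the aryl group then shifts from boron to carbon (C4–C4a). The feature used is that C3–C4 is an unsubstituted bridge between an arene carbon and an oxygen-bearing quaternary stereocentre. Quinone-ketal ring closure and a B-alkyl Suzuki coupling with an epoxygeraniol-derived vinyl iodide finish the target.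

Key step: step 5

Remark: the SMILES is read as 2S at the chroman carbon and 7'S,8'R for the side-chain diol (the anti diol of a 7'E alkene, side chain numbered from the carbon on C2); all steps are planned for these descriptors.

Step 1
Reactants: 1 4-methoxy-2-methylphenol
Product: 2 2-bromo-4-methoxy-6-methylphenol
Conditions: NBS, CH2Cl2, 0 °C
Reagents that add atoms: N-bromosuccinimide, O=C1CCC(=O)N1Br
Why: Electrophilic aromatic bromination should go to the only free position ortho to the hydroxyl group, the strongest director, because the para position is blocked by methoxy.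

Step 2
Reactants: 2 2-bromo-4-methoxy-6-methylphenol
Product: 3 1-bromo-2,5-dimethoxy-3-methylbenzene
Conditions: MeI, K2CO3, DMF, 20 °C
Reagents that add atoms: iodomethane, CI
Why: Williamson O-methylation of the phenoxide gives the hydroquinone dimethyl ether that is later unmasked oxidatively; no stereocentre is involved.

Step 3
Reactants: 4 (S)-lactic acid; 5 pivalaldehyde
Product: 6 (2S,5S)-2-tert-butyl-5-methyl-1,3-dioxolan-4-one
Conditions: p-TsOH (cat.), H2SO4 (cat.), pentane, reflux, water separator; crystallisation at −78 °C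
Reagents that add atoms: none
Why: Acid-catalysed acetalisation with removal of water should set the acetal centre cis to the methyl group under thermodynamic control by the lactic acid stereocentre, and the cis isomer is purified by cold crystallisation.

Step 4
Reactants: 6 (2S,5S)-2-tert-butyl-5-methyl-1,3-dioxolan-4-one
Product: 7 (2R,5R)-5-bromo-2-tert-butyl-5-methyl-1,3-dioxolan-4-one
Conditions: NBS, AIBN (cat.), PhCF3, 80 °C
Reagents that add atoms: N-bromosuccinimide, O=C1CCC(=O)N1Br
Why: Wohl–Ziegler radical bromination at the captodatively activated C5–H should give the tertiary bromide; the acetal carbon keeps its geometry (its descriptor changes only through priorities) and will relay the chirality, while the C5 configuration is irrelevant because C5 becomes a radical.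

Step 5
Reactants: 3 1-bromo-2,5-dimethoxy-3-methylbenzene; 8 vinylboronic acid pinacol ester; 7 (2R,5R)-5-bromo-2-tert-butyl-5-methyl-1,3-dioxolan-4-one
Product: 11 (2S,5R)-2-tert-butyl-5-[2-(2,5-dimethoxy-3-methylphenyl)-2-(4,4,5,5-tetramethyl-1,3,2-dioxaborolan-2-yl)ethyl]-5-methyl-1,3-dioxolan-4-one (both epimers at the boron-bearing carbon), via aryllithium 9 (not isolated), via vinylboron ate complex 10 (not isolated)
Conditions: n-BuLi, THF, −78 °C; 8, −78 → 0 °C; then 7, Ru(bpy)3Cl2 (1 mol %), MeCN, blue LEDs, 20 °C
Reagents that add atoms: none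
Why: Bromine–lithium exchange gives 9, which adds to boron of 8 to give ate complex 10; photoexcited divalent ruthenium then starts a chain in which the captodative C5 radical from 7 adds to the unsubstituted vinyl terminus of 10 (future C2–C3), the resulting α-boryl radical anion is oxidised by a further molecule of 7, and the electron-rich aryl group migrates 1,2 from boron to carbon (future C4–C4a). The closest known reaction type is the radical–polar crossover three-component coupling of vinylboron ate complexes with α-halo carbonyl compounds. No ring is closed here; the dihydropyran ring is closed later at O1–C8a. The new quaternary centre (future C2) is controlled by the tert-butyl group of the acetal, which shields one face of the planar dioxolanonyl radical so that the new C–C bond forms anti to it and the methyl group stays cis (net retention of the lactic acid configuration); the boron-bearing carbon forms without control and is erased in step 6. The step needs attack at the CH2 terminus (secured by α-boryl stabilisation of the adduct radical and by the bulk of the tertiary radical), migration of aryl and not of a pinacol oxygen (secured by the migratory aptitude of the 2,5-dimethoxyaryl group), and no dehydrobromination of 7 (secured by complete ate formation before 7 is added, since 10 is a poor base).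

Step 6
Reactants: 11 the benzylic boronate from step 5
Product: 12 (2S,5R)-2-tert-butyl-5-[2-(2,5-dimethoxy-3-methylphenyl)ethyl]-5-methyl-1,3-dioxolan-4-one
Conditions: Bu4NF·3H2O, toluene, 60 °C
Reagents that add atoms: none
Why: Fluoride-promoted protodeboronation of the secondary benzylic pinacol boronate through its fluoroborate should leave C4 as CH2 and remove the uncontrolled stereocentre.

Step 7
Reactants: 12 (2S,5R)-2-tert-butyl-5-[2-(2,5-dimethoxy-3-methylphenyl)ethyl]-5-methyl-1,3-dioxolan-4-one
Product: 13 (2R)-4-(2,5-dimethoxy-3-methylphenyl)-2-methylbutane-1,2-diol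
Conditions: LiAlH4, THF, 0 → 20 °C
Reagents that add atoms: none
Why: Hydride reduction of the lactone acetal should release the 1,2-diol and the auxiliary as neopentyl alcohol; the quaternary carbinol centre is not touched and keeps its configuration.

Step 8
Reactants: 13 (2R)-4-(2,5-dimethoxy-3-methylphenyl)-2-methylbutane-1,2-diol
Product: 14 2-[(3R)-3,4-dihydroxy-3-methylbutyl]-6-methylcyclohexa-2,5-diene-1,4-dione
Conditions: (NH4)2Ce(NO3)6, MeCN/H2O, 0 °C
Reagents that add atoms: water, O
Why: Oxidative demethylation of the para-dimethoxyarene by tetravalent cerium should give the para-benzoquinone without touching the diol stereocentre.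

Step 9
Reactants: 14 2-[(3R)-3,4-dihydroxy-3-methylbutyl]-6-methylcyclohexa-2,5-diene-1,4-dione
Product: 16 (2R)-2-(hydroxymethyl)-2,8-dimethyl-3,4-dihydro-2H-chromen-6-ol, via bridged quinone monoketal 15 (not isolated)
Conditions: p-TsOH (cat.), 4 Å MS, CH2Cl2, 20 °C; then H2 (1 atm), Pd/C, EtOAc, 20 °C
Reagents that add atoms: none
Why: Intramolecular ketalisation of the quinone carbonyl next to the side chain by both hydroxyl groups, then reductive aromatisation of the quinone monoketal with loss of the primary alkoxide, should close the ring at O1–C8a with retention at C2 because the C2–O bond is never broken.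

Step 10
Reactants: 16 (2R)-2-(hydroxymethyl)-2,8-dimethyl-3,4-dihydro-2H-chromen-6-ol
Product: 17 [(2R)-6-(methoxymethoxy)-2,8-dimethyl-3,4-dihydro-2H-chromen-2-yl]methanol
Conditions: NaH (1 equiv), DMF, 0 °C; MOMCl
Reagents that add atoms: chloromethyl methyl ether, COCCl
Why: Williamson-type alkylation of the phenoxide, which forms selectively because the phenol is far more acidic than the primary alcohol, protects the oxidation-sensitive chromanol.

Step 11
Reactants: 17 [(2R)-6-(methoxymethoxy)-2,8-dimethyl-3,4-dihydro-2H-chromen-2-yl]methanol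
Product: 18 (2R)-6-(methoxymethoxy)-2,8-dimethyl-3,4-dihydro-2H-chromene-2-carbaldehyde
Conditions: Dess–Martin periodinane, NaHCO3, CH2Cl2, 20 °C
Reagents that add atoms: none
Why: Dess–Martin oxidation of the primary alcohol gives an aldehyde that has no α-hydrogen and so cannot epimerise.

Step 12
Reactants: 18 (2R)-6-(methoxymethoxy)-2,8-dimethyl-3,4-dihydro-2H-chromene-2-carbaldehyde
Product: 19 (2R)-2-ethenyl-6-(methoxymethoxy)-2,8-dimethyl-3,4-dihydro-2H-chromene
Conditions: Ph3PCH3Br, KN(SiMe3)2, THF, 0 → 20 °C
Reagents that add atoms: methyltriphenylphosphonium bromide, C[P+](c1ccccc1)(c1ccccc1)c1ccccc1.[Br-]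
Why: Wittig methylenation of the non-enolisable aldehyde installs the vinyl handle (C1'–C2') without touching the stereocentre.

Step 13
Reactants: 20 geraniol
Product: 21 [(2S,3S)-3-methyl-3-(4-methylpent-3-en-1-yl)oxiran-2-yl]methanol
Conditions: Ti(OiPr)4 (cat.), L-(+)-diethyl tartrate (cat.), t-BuOOH, 4 Å MS, CH2Cl2, −20 °C
Reagents that add atoms: tert-butyl hydroperoxide, CC(C)(C)OO
Why: Sharpless asymmetric epoxidation with L-(+)-tartrate should deliver oxygen to the face that gives the (2S,3S)-epoxide, and the distal alkene, which has no allylic hydroxyl, is left alone.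

Step 14
Reactants: 21 [(2S,3S)-3-methyl-3-(4-methylpent-3-en-1-yl)oxiran-2-yl]methanol
Product: 22 [(2S,3S)-3-methyl-3-(4-methylpent-3-en-1-yl)oxiran-2-yl]methyl 4-methylbenzenesulfonate
Conditions: TsCl, Et3N, DMAP (cat.), CH2Cl2, 0 °C
Reagents that add atoms: 4-methylbenzenesulfonyl chloride, Cc1ccc(cc1)S(Cl)(=O)=O
Why: Sulfonylation of the primary alcohol activates C1 for substitution without touching the epoxide stereocentres.

Step 15
Reactants: 22 the epoxy tosylate from step 14; 23 1-(trimethylsilyl)propyne
Product: 26 (2S,3S)-2-(but-3-yn-1-yl)-3-methyl-3-(4-methylpent-3-en-1-yl)oxirane, via lithiated silylpropyne 24 (not isolated), via silylated epoxy alkyne 25 (not isolated)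
Conditions: 23, n-BuLi, THF, −78 °C; 22, THF/DMPU, −78 → 0 °C; then K2CO3, MeOH, 20 °C
Reagents that add atoms: none
Why: Propargylic lithiation of 23 and SN2 displacement of the primary tosylate, which should be faster than attack on the hindered trisubstituted epoxide, followed by methanolysis of the alkynyl C–Si bond, extends the chain with both epoxide centres retained.

Step 16
Reactants: 26 (2S,3S)-2-(but-3-yn-1-yl)-3-methyl-3-(4-methylpent-3-en-1-yl)oxirane
Product: 27 (5S,6R)-6,10-dimethylundec-9-en-1-yne-5,6-diol
Conditions: HClO4 (3 % aq.), THF, 0 °C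
Reagents that add atoms: water, O
Why: Acid-catalysed epoxide hydrolysis should proceed by attack of water at the tertiary carbon with inversion (borderline SN2), which gives the anti diol with C5 retained and C6 inverted.

Step 17
Reactants: 27 (5S,6R)-6,10-dimethylundec-9-en-1-yne-5,6-diol
Product: 28 (1E,5S,6R)-1-iodo-2,6,10-trimethylundeca-1,9-diene-5,6-diol
Conditions: AlMe3 (excess), Cp2ZrCl2, CH2Cl2, 0 → 20 °C; then I2, THF, −30 °C
Reagents that add atoms: trimethylaluminium, C[Al](C)C; iodine, II
Why: Negishi zirconium-catalysed carboalumination adds methyl and aluminium syn across the terminal alkyne (methyl to the internal carbon) and iodinolysis with retention should give the (E)-vinyl iodide, with the diol masked as aluminium alkoxides by the excess AlMe3.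

Step 18
Reactants: 19 (2R)-2-ethenyl-6-(methoxymethoxy)-2,8-dimethyl-3,4-dihydro-2H-chromene; 28 (1E,5S,6R)-1-iodo-2,6,10-trimethylundeca-1,9-diene-5,6-diol
Product: 30 (3E,7S,8R)-1-[(2S)-6-(methoxymethoxy)-2,8-dimethyl-3,4-dihydro-2H-chromen-2-yl]-4,8,12-trimethyltrideca-3,11-diene-7,8-diol, via alkylborane 29 (not isolated)
Conditions: 9-BBN, THF, 0 → 20 °C; then 28, Pd(dppf)Cl2 (5 mol %), AsPh3, Cs2CO3, DMF/H2O, 20 °C
Reagents that add atoms: none
Why: Anti-Markovnikov hydroboration of the vinyl group and B-alkyl Suzuki–Miyaura coupling with retention of the (E)-alkene geometry join the fragments at C2'–C3' without touching any stereocentre.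

Step 19
Reactants: 30 the methoxymethyl ether from step 18
Product: 31 (2S)-2-[(3E,7S,8R)-7,8-dihydroxy-4,8,12-trimethyltrideca-3,11-dien-1-yl]-2,8-dimethyl-3,4-dihydro-2H-chromen-6-ol
Conditions: HCl (0.5 M), MeOH, 20 °C
Reagents that add atoms: none
Why: Acid-catalysed methanolysis of the aryl methoxymethyl acetal under conditions mild enough for the trisubstituted alkenes and the diol should release the free chromanol.

Compound list
1 | 4-methoxy-2-methylphenol | Cc1cc(OC)ccc1O | starting material
2 | 2-bromo-4-methoxy-6-methylphenol | Cc1cc(OC)cc(Br)c1O | intermediate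
3 | 1-bromo-2,5-dimethoxy-3-methylbenzene | COc1cc(C)c(OC)c(Br)c1 | intermediate
4 | (S)-lactic acid, (2S)-2-hydroxypropanoic acid | C[C@H](O)C(=O)O | starting material
5 | pivalaldehyde, 2,2-dimethylpropanal | CC(C)(C)C=O | starting material
6 | (2S,5S)-2-tert-butyl-5-methyl-1,3-dioxolan-4-one (tert-butyl and methyl cis) | C[C@@H]1O[C@H](C(C)(C)C)OC1=O | intermediate
7 | (2R,5R)-5-bromo-2-tert-butyl-5-methyl-1,3-dioxolan-4-one (tert-butyl and methyl cis, bromine trans to tert-butyl) | C[C@]1(Br)O[C@H](C(C)(C)C)OC1=O | intermediate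
8 | vinylboronic acid pinacol ester, 2-ethenyl-4,4,5,5-tetramethyl-1,3,2-dioxaborolane | C=CB1OC(C)(C)C(C)(C)O1 | starting material
9 | (2,5-dimethoxy-3-methylphenyl)lithium | [Li]c1cc(OC)cc(C)c1OC | intermediate
10 | lithium (2,5-dimethoxy-3-methylphenyl)(ethenyl)(2,3-dimethylbutane-2,3-diolato)borate | [Li+].C=C[B-]1(c2cc(OC)cc(C)c2OC)OC(C)(C)C(C)(C)O1 | intermediate
11 | (2S,5R)-2-tert-butyl-5-[2-(2,5-dimethoxy-3-methylphenyl)-2-(4,4,5,5-tetramethyl-1,3,2-dioxaborolan-2-yl)ethyl]-5-methyl-1,3-dioxolan-4-one (both epimers at the boron-bearing carbon; new chain trans to tert-butyl) | C[C@]1(CC(B2OC(C)(C)C(C)(C)O2)c2cc(OC)cc(C)c2OC)O[C@H](C(C)(C)C)OC1=O | intermediate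
12 | (2S,5R)-2-tert-butyl-5-[2-(2,5-dimethoxy-3-methylphenyl)ethyl]-5-methyl-1,3-dioxolan-4-one | C[C@]1(CCc2cc(OC)cc(C)c2OC)O[C@H](C(C)(C)C)OC1=O | intermediate
13 | (2R)-4-(2,5-dimethoxy-3-methylphenyl)-2-methylbutane-1,2-diol | C[C@](O)(CO)CCc1cc(OC)cc(C)c1OC | intermediate
14 | 2-[(3R)-3,4-dihydroxy-3-methylbutyl]-6-methylcyclohexa-2,5-diene-1,4-dione | C[C@](O)(CO)CCC1=CC(=O)C=C(C)C1=O | intermediate
15 | bridged quinone monoketal of 14: both hydroxyl groups added to the carbonyl carbon flanked by the methyl-bearing and the chain-bearing ring carbons (2,8-dimethyl-3,4-dihydro-2H-8a,2-(epoxymethano)chromen-6-one, 2R, ketal carbon fixed by the bridge) | CC1=CC(=O)C=C2CC[C@]3(C)CO[C@]12O3 | intermediate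
16 | (2R)-2-(hydroxymethyl)-2,8-dimethyl-3,4-dihydro-2H-chromen-6-ol | C[C@]1(CO)CCc2cc(O)cc(C)c2O1 | intermediate
17 | [(2R)-6-(methoxymethoxy)-2,8-dimethyl-3,4-dihydro-2H-chromen-2-yl]methanol | C[C@]1(CO)CCc2cc(OCOC)cc(C)c2O1 | intermediate
18 | (2R)-6-(methoxymethoxy)-2,8-dimethyl-3,4-dihydro-2H-chromene-2-carbaldehyde | C[C@]1(C=O)CCc2cc(OCOC)cc(C)c2O1 | intermediate
19 | (2R)-2-ethenyl-6-(methoxymethoxy)-2,8-dimethyl-3,4-dihydro-2H-chromene | C[C@]1(C=C)CCc2cc(OCOC)cc(C)c2O1 | intermediate
20 | geraniol, (2E)-3,7-dimethylocta-2,6-dien-1-ol | CC(C)=CCC/C(C)=C/CO | starting material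
21 | [(2S,3S)-3-methyl-3-(4-methylpent-3-en-1-yl)oxiran-2-yl]methanol | CC(C)=CCC[C@]1(C)O[C@H]1CO | intermediate
22 | [(2S,3S)-3-methyl-3-(4-methylpent-3-en-1-yl)oxiran-2-yl]methyl 4-methylbenzenesulfonate | CC(C)=CCC[C@]1(C)O[C@H]1COS(=O)(=O)c1ccc(C)cc1 | intermediate
23 | 1-(trimethylsilyl)propyne, trimethyl(prop-1-yn-1-yl)silane | CC#C[Si](C)(C)C | starting material
24 | 3-lithio-1-(trimethylsilyl)propyne | [Li]CC#C[Si](C)(C)C | intermediate
25 | trimethyl{4-[(2S,3S)-3-methyl-3-(4-methylpent-3-en-1-yl)oxiran-2-yl]but-1-yn-1-yl}silane | CC(C)=CCC[C@]1(C)O[C@H]1CCC#C[Si](C)(C)C | intermediate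
26 | (2S,3S)-2-(but-3-yn-1-yl)-3-methyl-3-(4-methylpent-3-en-1-yl)oxirane | CC(C)=CCC[C@]1(C)O[C@H]1CCC#C | intermediate
27 | (5S,6R)-6,10-dimethylundec-9-en-1-yne-5,6-diol | CC(C)=CCC[C@@](C)(O)[C@@H](O)CCC#C | intermediate
28 | (1E,5S,6R)-1-iodo-2,6,10-trimethylundeca-1,9-diene-5,6-diol | CC(C)=CCC[C@@](C)(O)[C@@H](O)CC/C(C)=C/I | intermediate
29 | 9-{2-[(2S)-6-(methoxymethoxy)-2,8-dimethyl-3,4-dihydro-2H-chromen-2-yl]ethyl}-9-borabicyclo[3.3.1]nonane | C[C@]1(CCB2C3CCCC2CCC3)CCc2cc(OCOC)cc(C)c2O1 | intermediate
30 | (3E,7S,8R)-1-[(2S)-6-(methoxymethoxy)-2,8-dimethyl-3,4-dihydro-2H-chromen-2-yl]-4,8,12-trimethyltrideca-3,11-diene-7,8-diol | CC(C)=CCC[C@@](C)(O)[C@@H](O)CC/C(C)=C/CC[C@@]1(C)CCc2cc(OCOC)cc(C)c2O1 | intermediate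
31 | (2S)-2-[(3E,7S,8R)-7,8-dihydroxy-4,8,12-trimethyltrideca-3,11-dien-1-yl]-2,8-dimethyl-3,4-dihydro-2H-chromen-6-ol | CC(C)=CCC[C@@](C)(O)[C@@H](O)CC/C(C)=C/CC[C@@]1(C)CCc2cc(O)cc(C)c2O1 | target

Total step count: 19. Longest linear sequence: 12 steps (steps 3 to 12, then 18 and 19, from lactic acid; equally steps 1, 2, 5 to 12, 18 and 19 from the phenol).

Steps most likely to fail:

1. Step 5. The hindered tertiary radical may add too slowly to the vinylboron ate complex, so that dehydrobromination of 7 or protonation of the ate complex takes over and the chain does not propagate. The fallback is a nickel-catalysed reductive three-component alkylarylation, which still forms C2–C3 and C4–C4a in one operation. It sets out from 3, which is converted (n-BuLi, THF, −78 °C, then I2) into 1-iodo-2,5-dimethoxy-3-methylbenzene F1. F1, 8 and 7 are then combined with NiCl2(dme), 4,4'-di-tert-butyl-2,2'-bipyridine and tetrakis(dimethylamino)ethylene in THF at 20 °C. The same dioxolanonyl radical should add to 8 anti to tert-butyl, and the α-boryl radical is captured by an arylnickel species that reductively eliminates. The fallback comes back to the route at 11.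

2. Step 6. Protodeboronation may stall because the electron-rich benzylic fluoroborate is protonated only slowly, or the lactone acetal may be cleaved by the basic fluoride. The fallback replaces protonolysis by oxidation and ionic deoxygenation. It sets out from 11, which is oxidised (NaBO3·4H2O, THF/H2O, 20 °C) to (2S,5R)-2-tert-butyl-5-[2-(2,5-dimethoxy-3-methylphenyl)-2-hydroxyethyl]-5-methyl-1,3-dioxolan-4-one F2. The benzylic hydroxyl of F2 is then removed by ionic hydrogenation (Et3SiH, CF3CO2H, CH2Cl2, 0 °C) through the dimethoxybenzyl cation. The fallback comes back at 12.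

3. Step 15. The propargyl anion may attack the epoxide or couple through its allenyl terminus instead of displacing the tosylate cleanly. The fallback moves the C–C bond formation to the opening of a terminal epoxide. It sets out from 22, which is hydrolysed (HClO4 aq., THF, 0 °C, inversion at the tertiary carbon) to (2S,3R)-2,3-dihydroxy-3,7-dimethyloct-6-en-1-yl 4-methylbenzenesulfonate F3. K2CO3 in MeOH closes F3 to (2R)-6-methyl-2-[(2S)-oxiran-2-yl]hept-5-en-2-ol F4. Opening of F4 at its CH2 terminus with 24 (2.2 equiv, BF3·OEt2, THF, −78 °C) should give (5S,6R)-6,10-dimethyl-1-(trimethylsilyl)undec-9-en-1-yne-5,6-diol F5. Desilylation of F5 (K2CO3, MeOH) comes back to the route at 27, so that steps 15 and 16 are both replaced.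

Further compounds
F1 | step 5 | 1-iodo-2,5-dimethoxy-3-methylbenzene | COc1cc(C)c(OC)c(I)c1
F2 | step 6 | (2S,5R)-2-tert-butyl-5-[2-(2,5-dimethoxy-3-methylphenyl)-2-hydroxyethyl]-5-methyl-1,3-dioxolan-4-one (both carbinol epimers) | C[C@]1(CC(O)c2cc(OC)cc(C)c2OC)O[C@H](C(C)(C)C)OC1=O
F3 | step 15 | (2S,3R)-2,3-dihydroxy-3,7-dimethyloct-6-en-1-yl 4-methylbenzenesulfonate | CC(C)=CCC[C@@](C)(O)[C@@H](O)COS(=O)(=O)c1ccc(C)cc1
F4 | step 15 | (2R)-6-methyl-2-[(2S)-oxiran-2-yl]hept-5-en-2-ol | CC(C)=CCC[C@@](C)(O)[C@@H]1CO1
F5 | step 15 | (5S,6R)-6,10-dimethyl-1-(trimethylsilyl)undec-9-en-1-yne-5,6-diol | CC(C)=CCC[C@@](C)(O)[C@@H](O)CCC#C[Si](C)(C)C
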